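**Retrosynthetic overview**
- The target is reached by cleaving two aryl silyl ethers from a bis(silyl) furofuranone that already carries all four stereocentres.
- Key disconnection: the C3–C3a bond and the lactone C1–O2 bond are made in one operation. A carbene-generated homoenolate (nucleophilic β-carbon) of a 2-aryl-2,5-dihydrofuran-3-carbaldehyde adds to silylated syringaldehyde, then acyl transfer closes the lactone.
- The dihydrofuran enal comes from silylated coniferaldehyde and glycolaldehyde by an amine-catalysed oxa-Michael/aldol condensation, which sets the first stereocentre (C6 of the target).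
- Ring order: the oxygen five-ring bearing the guaiacyl group is formed first, the γ-lactone second.

Assumption: locants of the bicycle follow furo[3,4-c]furan numbering (C1 carbonyl, O2, C3, C3a, C4, O5, C6, C6a), in which the given SMILES is (3S,3aR,6S,6aS), cis-fused with both aryl groups exo; the dihydrofuran is numbered O1, C2 (aryl), C3 (CHO), C4, C5.

**Step 1**
Reactants: 1 (E)-coniferaldehyde
Product: 2 (E)-3-[4-(tert-butyldimethylsilyloxy)-3-methoxyphenyl]prop-2-enal
Conditions: t-BuMe2SiCl (1.2 equiv), imidazole (2.5 equiv), DMF, 0 °C to rt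
Reagents that add atoms: tert-butyldimethylsilyl chloride, CC(C)(C)[Si](C)(C)Cl
Why: Imidazole-promoted O-silylation of the phenol (Corey protocol) masks the acidic OH, which would otherwise quench the amine and carbene catalysts of steps 3 and 4, and it leaves the enal untouched.

**Step 2**
Reactants: 3 syringaldehyde
Product: 4 4-(tert-butyldimethylsilyloxy)-3,5-dimethoxybenzaldehyde
Conditions: t-BuMe2SiCl (1.5 equiv), imidazole (3 equiv), DMF, 40 °C
Reagents that add atoms: tert-butyldimethylsilyl chloride, CC(C)(C)[Si](C)(C)Cl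
Why: The same O-silylation, run warm because the phenol is flanked by two methoxy groups, removes the phenoxide that would make the aldehyde a vinylogous carboxylate and useless as an electrophile.

**Step 3**
Reactants: 2 (E)-3-[4-(tert-butyldimethylsilyloxy)-3-methoxyphenyl]prop-2-enal; 5 glycolaldehyde dimer (0.75 equiv)
Product: 7 (R)-2-[4-(tert-butyldimethylsilyloxy)-3-methoxyphenyl]-2,5-dihydrofuran-3-carbaldehyde, via aldol adduct 6 (not isolated)
Conditions: (S)-2-[diphenyl(trimethylsilyloxy)methyl]pyrrolidine (20 mol %), PhCO2H (20 mol %), CHCl3, rt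
Reagents that add atoms: none
Why: Proposed new method: iminium activation of 2 lets the hydroxyl of monomeric glycolaldehyde add to the β-carbon on the Si face left open by the CPh2OSiMe3 group (setting C2 as R), the resulting enamine closes onto the tethered aldehyde (aldol) and loss of water gives the conjugated enal, the closest known reaction types being the amine-catalysed thia-Michael/aldol condensation of 1,4-dithiane-2,5-diol with enals and the oxa-Michael/aldol cascades of salicylaldehydes and of dihydroxyacetone dimer with enals.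

**Step 4**
Reactants: 7 (R)-2-[4-(tert-butyldimethylsilyloxy)-3-methoxyphenyl]-2,5-dihydrofuran-3-carbaldehyde; 4 4-(tert-butyldimethylsilyloxy)-3,5-dimethoxybenzaldehyde (2 equiv)
Product: 9 (3S,3aR,6S,6aS)-6-[4-(tert-butyldimethylsilyloxy)-3-methoxyphenyl]-3-[4-(tert-butyldimethylsilyloxy)-3,5-dimethoxyphenyl]tetrahydro-1H,3H-furo[3,4-c]furan-1-one, via acyl imidazolium alkoxide 8 (not isolated)
Conditions: 1,3-bis(2,4,6-trimethylphenyl)imidazolium chloride (15 mol %), 1,8-diazabicyclo[5.4.0]undec-7-ene (15 mol %), LiCl (1 equiv), THF, 4 Å MS, 40 °C, Ar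
Reagents that add atoms: none
Why: Proposed new method: the carbene adds to the formyl group of 7 and proton transfer gives the extended Breslow intermediate, a homoenolate whose ring carbon C4 attacks the lithium-activated aldehyde carbon of 4 on the face anti to the C2 aryl group with the incoming aryl turned away from the ring (setting C3a and C3), after which the enol azolium equilibrates with the acyl azolium and only the cis-disposed epimer can be closed by the alkoxide (setting C6a and releasing the carbene), the closest known reaction type being the N-heterocyclic-carbene-catalysed homoenolate annulation of enals with aldehydes to γ-butyrolactones, here extended to an α-branched cyclic enal.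

**Step 5**
Reactants: 9 (3S,3aR,6S,6aS)-6-[4-(tert-butyldimethylsilyloxy)-3-methoxyphenyl]-3-[4-(tert-butyldimethylsilyloxy)-3,5-dimethoxyphenyl]tetrahydro-1H,3H-furo[3,4-c]furan-1-one
Product: 10 (3S,3aR,6S,6aS)-6-(4-hydroxy-3-methoxyphenyl)-3-(4-hydroxy-3,5-dimethoxyphenyl)tetrahydro-1H,3H-furo[3,4-c]furan-1-one
Conditions: Bu4NF (2.5 equiv), AcOH (2.5 equiv), THF, 0 °C
Reagents that add atoms: none
Why: Fluoride cleaves both aryl silyl ethers through Si–F bond formation while acetic acid keeps the freed phenols protonated, so the para-hydroxybenzylic C–O bonds do not ionise to quinone methides and no stereocentre is touched.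

**Compound list**
1 | (E)-coniferaldehyde, (E)-3-(4-hydroxy-3-methoxyphenyl)prop-2-enal | COc1cc(/C=C/C=O)ccc1O | starting material
2 | (E)-3-[4-(tert-butyldimethylsilyloxy)-3-methoxyphenyl]prop-2-enal | COc1cc(/C=C/C=O)ccc1O[Si](C)(C)C(C)(C)C | intermediate
3 | syringaldehyde, 4-hydroxy-3,5-dimethoxybenzaldehyde | COc1cc(C=O)cc(OC)c1O | starting material
4 | 4-(tert-butyldimethylsilyloxy)-3,5-dimethoxybenzaldehyde | COc1cc(C=O)cc(OC)c1O[Si](C)(C)C(C)(C)C | intermediate
5 | glycolaldehyde dimer, 1,4-dioxane-2,5-diol (stereoisomer mixture) | OC1COC(O)CO1 | starting material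
6 | aldol adduct, (2S)-2-[4-(tert-butyldimethylsilyloxy)-3-methoxyphenyl]-4-hydroxytetrahydrofuran-3-carbaldehyde (C3/C4 mixture, same spatial arrangement at C2 as in 7) | COc1cc([C@H]2OCC(O)C2C=O)ccc1O[Si](C)(C)C(C)(C)C | intermediate (not isolated)
7 | (R)-2-[4-(tert-butyldimethylsilyloxy)-3-methoxyphenyl]-2,5-dihydrofuran-3-carbaldehyde | COc1cc([C@H]2OCC=C2C=O)ccc1O[Si](C)(C)C(C)(C)C | intermediate
8 | acyl imidazolium alkoxide: 1,3-dimesityl-2-acylimidazolium zwitterion of the (2S,3S,4R)-tetrahydrofuran carrying the silylated guaiacyl group at C2, the acyl group at C3 and the (S)-aryl(oxido)methyl group at C4 | COc1cc([C@H]2OC[C@H]([C@H]([O-])c3cc(OC)c(O[Si](C)(C)C(C)(C)C)c(OC)c3)[C@@H]2C(=O)c2n(-c3c(C)cc(C)cc3C)cc[n+]2-c2c(C)cc(C)cc2C)ccc1O[Si](C)(C)C(C)(C)C | intermediate (not isolated)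
9 | (3S,3aR,6S,6aS)-6-[4-(tert-butyldimethylsilyloxy)-3-methoxyphenyl]-3-[4-(tert-butyldimethylsilyloxy)-3,5-dimethoxyphenyl]tetrahydro-1H,3H-furo[3,4-c]furan-1-one | COc1cc([C@H]2OC[C@H]3[C@@H]2C(=O)O[C@@H]3c2cc(OC)c(O[Si](C)(C)C(C)(C)C)c(OC)c2)ccc1O[Si](C)(C)C(C)(C)C | intermediate
10 | (3S,3aR,6S,6aS)-6-(4-hydroxy-3-methoxyphenyl)-3-(4-hydroxy-3,5-dimethoxyphenyl)tetrahydro-1H,3H-furo[3,4-c]furan-1-one (CNP0142585.1) | COc1cc([C@H]2OC[C@H]3[C@@H]2C(=O)O[C@@H]3c2cc(OC)c(O)c(OC)c2)ccc1O | target

**Totals**
Total step count: 5. Longest linear sequence: 4 steps (1 → 2 → 7 → 9 → 10).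

**Steps most likely to fail**

Step 4 (highest risk). The α-branched enal 7 may form its Breslow intermediate slowly, and the electron-rich aldehyde 4 is a weak electrophile. The C3 configuration (aryl exo rather than endo) rests on a transition-state argument, not on thermodynamics, and ordinary acyclic enals favour the opposite (cis) relationship in this annulation, so the C3 epimer may well be the major product. The enol azolium could also ring-open by β-alkoxide loss.

Fallback: it sets out from 7 and 4 and comes back at 9, and it makes the same C3–C3a bond with a stoichiometric acyl-anion equivalent. Enal 7 is oxidised (NaClO2, NaH2PO4, 2-methyl-2-butene, t-BuOH/H2O) to the carboxylic acid F1 and esterified (Me3SiCHN2, MeOH/toluene) to the methyl ester F2. Aldehyde 4 is converted with propane-1,3-dithiol and catalytic I2 in CH2Cl2 into the aryl dithiane F3. Lithiated F3 (n-BuLi, THF/DMPU, −78 °C) adds 1,4 to F2 anti to the C2 aryl group to give the dithianyl ester F4. MeI/CaCO3 in aqueous MeCN unmasks the aryl ketone F5, which is reduced at once under reagent control ((R)-1-methyl-3,3-diphenyl-tetrahydro-1H,3H-pyrrolo[1,2-c][1,3,2]oxazaborole, BH3·SMe2, THF, −20 °C) to the (S)-carbinol, the hydroxy ester F6. Catalytic 1,8-diazabicyclo[5.4.0]undec-7-ene in toluene then epimerises the ester-bearing carbon as far as needed and closes the cis-fused lactone 9 with loss of methanol.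

Step 3. Glycolaldehyde may react through its own enamine (C–C Michael addition or self-aldol) instead of through its hydroxyl, or the reversible oxa-Michael step may erode the ee.

Fallback: it sets out from 2 and comes back at 7, using the precedented dihydroxyacetone cascade followed by excision of one carbon. Enal 2 and dihydroxyacetone dimer, with the same amine catalyst and PhCO2H in CHCl3, give by oxa-Michael/aldol/hemiacetalisation the bicyclic lactol F7. NaIO4 in aqueous THF cleaves the tertiary/primary 1,2-diol of its open hydroxy aldehyde form to the β-keto aldehyde F8 (present as its hydroxymethylene enol). i-PrI/K2CO3 in acetone gives the isopropoxymethylene ketone F9. NaBH4/CeCl3·7H2O in MeOH at 0 °C reduces the ketone to the allylic alcohol F10, and dilute HCl in THF hydrolyses the enol ether with allylic transposition to enal 7.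

Step 5. Any free phenoxide para to the benzylic lactone C–O bond can expel the carboxylate as a quinone methide, which would epimerise C3 or open the ring.

Fallback: it sets out from 9 and comes back at 10 without ever liberating a phenoxide. CsF/Ac2O in DMF at 0 °C exchanges silyl for acetyl in situ to give the diacetate F11, and NH4OAc in aqueous MeOH at rt then removes the aryl acetates at neutral pH to give 10.

**Further compounds**
F1 | step 4 | (R)-2-[4-(tert-butyldimethylsilyloxy)-3-methoxyphenyl]-2,5-dihydrofuran-3-carboxylic acid | COc1cc([C@H]2OCC=C2C(=O)O)ccc1O[Si](C)(C)C(C)(C)C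
F2 | step 4 | methyl (R)-2-[4-(tert-butyldimethylsilyloxy)-3-methoxyphenyl]-2,5-dihydrofuran-3-carboxylate | COc1cc([C@H]2OCC=C2C(=O)OC)ccc1O[Si](C)(C)C(C)(C)C
F3 | step 4 | 2-[4-(tert-butyldimethylsilyloxy)-3,5-dimethoxyphenyl]-1,3-dithiane | COc1cc(C2SCCCS2)cc(OC)c1O[Si](C)(C)C(C)(C)C
F4 | step 4 | methyl (2S,4R)-2-[4-(tert-butyldimethylsilyloxy)-3-methoxyphenyl]-4-{2-[4-(tert-butyldimethylsilyloxy)-3,5-dimethoxyphenyl]-1,3-dithian-2-yl}tetrahydrofuran-3-carboxylate (C3 epimer mixture) | COc1cc([C@H]2OC[C@H](C3(c4cc(OC)c(O[Si](C)(C)C(C)(C)C)c(OC)c4)SCCCS3)C2C(=O)OC)ccc1O[Si](C)(C)C(C)(C)C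
F5 | step 4 | methyl (2S,4R)-4-[4-(tert-butyldimethylsilyloxy)-3,5-dimethoxybenzoyl]-2-[4-(tert-butyldimethylsilyloxy)-3-methoxyphenyl]tetrahydrofuran-3-carboxylate (C3 epimer mixture) | COc1cc([C@H]2OC[C@H](C(=O)c3cc(OC)c(O[Si](C)(C)C(C)(C)C)c(OC)c3)C2C(=O)OC)ccc1O[Si](C)(C)C(C)(C)C
F6 | step 4 | methyl (2S,4R)-4-{(S)-[4-(tert-butyldimethylsilyloxy)-3,5-dimethoxyphenyl](hydroxy)methyl}-2-[4-(tert-butyldimethylsilyloxy)-3-methoxyphenyl]tetrahydrofuran-3-carboxylate (C3 epimer mixture) | COc1cc([C@H]2OC[C@H]([C@H](O)c3cc(OC)c(O[Si](C)(C)C(C)(C)C)c(OC)c3)C2C(=O)OC)ccc1O[Si](C)(C)C(C)(C)C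
F7 | step 3 | (3aS,6S,6aR)-6-[4-(tert-butyldimethylsilyloxy)-3-methoxyphenyl]tetrahydro-1H,3H-furo[3,4-c]furan-1,3a(4H)-diol (cis-fused, anomeric mixture) | COc1cc([C@H]2OC[C@]3(O)COC(O)[C@H]23)ccc1O[Si](C)(C)C(C)(C)C
F8 | step 3 | (2S)-2-[4-(tert-butyldimethylsilyloxy)-3-methoxyphenyl]-4-oxotetrahydrofuran-3-carbaldehyde (drawn as the keto aldehyde, present as the hydroxymethylene enol; same spatial arrangement at C2 as in 7) | COc1cc([C@H]2OCC(=O)C2C=O)ccc1O[Si](C)(C)C(C)(C)C
F9 | step 3 | (R)-5-[4-(tert-butyldimethylsilyloxy)-3-methoxyphenyl]-4-[(propan-2-yloxy)methylidene]oxolan-3-one | COc1cc([C@H]2OCC(=O)C2=COC(C)C)ccc1O[Si](C)(C)C(C)(C)C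
F10 | step 3 | (5R)-5-[4-(tert-butyldimethylsilyloxy)-3-methoxyphenyl]-4-[(propan-2-yloxy)methylidene]oxolan-3-ol (carbinol epimer mixture) | COc1cc([C@H]2OCC(O)C2=COC(C)C)ccc1O[Si](C)(C)C(C)(C)C
F11 | step 5 | (3S,3aR,6S,6aS)-6-(4-acetoxy-3-methoxyphenyl)-3-(4-acetoxy-3,5-dimethoxyphenyl)tetrahydro-1H,3H-furo[3,4-c]furan-1-one | COc1cc([C@H]2OC[C@H]3[C@@H]2C(=O)O[C@@H]3c2cc(OC)c(OC(C)=O)c(OC)c2)ccc1OC(C)=O
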